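**The question.** You want to know when this flask holds most single product, and how long it stays near that. The violet run is this flask, followed so far. The grey run has less substrate and the same partner.

| setting | violet | grey | flask |
|---|---|---|---|
| substrate | 0.21 M | 0.10 M | 0.21 M |
| partner | 0.315 M | 0.315 M | 0.315 M |
| remark | the very flask that is asked about, followed so far | run made earlier |  |
| time |  |  | 4.0 d |

violet run (percent of the substrate charged)

| time / h | single product / % | substrate / % |
|---|---|---|
| 1.33 | 16.1 | 67.0 |
| 4.00 | 21.1 | 52.4 |
| 15.0 | 18.7 | 50.2 |
| 50.0 | 17.0 | 49.7 |

grey run (percent of the substrate charged)

| time / d | single product / % | substrate / % |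
|---|---|---|
| 0.0556 | 17.4 | 63.7 |
| 0.208 | 23.6 | 43.2 |
| 0.833 | 21.9 | 41.3 |
| 3.00 | 18.8 | 40.6 |

(standard deviation of a reading: 0.5 percentage points)

1. the moment within 4.0 d at which there is most single product
2. the amount of single product, in percent of the substrate charged, at that time
3. earliest time at which at least nineteen twentieths of that best amount are there, in d
4. latest time at which they still are, in d

**End state.** Violet substrate stalls near 49.7%, having used 0.106 M against 0.315 M of partner charged. So I take partner to be dying by another route as well, which makes it the limiting reagent. If ln[substrate] falls at a rate proportional to [partner], the stall follows from one quantity, the reach: ln(substrate charged over substrate at the stall) per unit of partner charged. The violet run gives 2.22 L mol⁻¹, the grey run 2.86 L mol⁻¹.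

**Two ways.** The two reaches part, so one of them cheats here. The last approach to the stall reads 0.648 h⁻¹ in violet and 0.542 h⁻¹ in grey, and on these scattered readings I take that to mean partner lasts longer in grey. Reach times this rate should be a capture constant, and the runs give 1.44 L mol⁻¹ h⁻¹ and 1.55 L mol⁻¹ h⁻¹. I read these as one constant within the scatter and carry it over, and I tie the grey reach to grey's lower substrate, the one setting in which the runs differ. This flask takes the violet reach.

**The peak.** By my reckoning from the violet readings, net single product per substrate used between the first two is 34.2%, and the fade between the second and third is 0.00218 h⁻¹ of the charge. If the gain decays at the violet rate, I estimate that it meets that fade at 0.232 d.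

**The forecast.** It gives 21.2% at 0.15 d, with a window from 0.11 d to 0.33 d, reasoning that “the maximum comes as the fast phase ends”. Its peak is earlier than mine.

**The flask.** The peak is 21.6% at 0.223 d, later than forecast, with the window from 0.118 d to 0.498 d. At that moment partner stands at 2.96% of its charge. Through the reach, that remainder puts substrate at 50.7%, and the flask holds 51.0%.

    substrate + partner → single product (k = 0.810 L mol⁻¹ h⁻¹)
    substrate + partner → other mono adduct (k = 0.680 L mol⁻¹ h⁻¹)
    partner + single product → bis adduct (k = 0.630 L mol⁻¹ h⁻¹)
    partner + other mono adduct → bis adduct (k = 1.50 L mol⁻¹ h⁻¹)
    single product ⇌ isomer of the product (K = 0.390, k = 0.0140 h⁻¹)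
    partner → decomposed reagent (k = 0.400 h⁻¹)

**Second flask.** In the neighbour flask, with the same substrate charge and 0.54 M of partner, the violet reach gives an estimate of 30.2% substrate at the end. The computed neighbour holds 28.7%.

The runs come from a simulation for substances that don't exist; noise was put on by code.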